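**Retrosynthetic overview**
- Target ⇐ chemoselective reduction of the δ-lactone in a bicyclic bis-lactone; the lactone ring carries the Z-olefin geometry and both oxygens of the 1,5-diol.
- δ-Lactone ⇐ ring-closing metathesis of a 2-substituted acrylate ester (last ring formed, opened again in the final step).
- Decalin ⇐ proton-initiated, catalyst-controlled bicyclisation of the fully assembled all-E trienyl ester: rings A and B form in one cascade that ends by loss of H-9 to the tetrasubstituted olefin (key step).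
- Acyclic ester ⇐ Pd-carbonylative union of the kinetic enol triflate of farnesylacetone with a butenolide homoallylic alcohol.
- Butenolide alcohol ⇐ furan-3-carbaldehyde by catalytic asymmetric allylation, then oxidative remodelling of the furan (first ring formed).

Assumption: (5E,9E)-farnesylacetone is bought as the geometrically pure E,E isomer (CAS 1117-52-8).

**Step 1**
Reactants: 1 furan-3-carbaldehyde
Product: 2 (1R)-1-(furan-3-yl)but-3-en-1-ol
Conditions: (R)-BINOL (10 mol %), Ti(Oi-Pr)4 (10 mol %), 4 Å MS, allylSnBu3, CH2Cl2, −20 °C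
Reagents that add atoms: allyltributylstannane, C=CC[Sn](CCCC)(CCCC)CCCC
Why: Keck catalytic asymmetric allylation, in which the (R)-BINOL–Ti(IV) Lewis acid directs allyl transfer to the Re face of the aryl aldehyde and so sets the (R)-carbinol that becomes the secondary alcohol centre of the target.

**Step 2**
Reactants: 2 (1R)-1-(furan-3-yl)but-3-en-1-ol
Product: 4 4-[(1R)-1-hydroxybut-3-en-1-yl]furan-2(5H)-one, via hydroxybutenolide 3 (not isolated)
Conditions: O2, hν (white LED), rose bengal (cat.), i-Pr2NEt, CH2Cl2, −78 °C; then NaBH4, EtOH, 0 °C; 1 M HCl work-up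
Reagents that add atoms: dioxygen, O=O
Why: Faulkner furan photooxygenation, in which [4+2] addition of singlet oxygen and Hünig-base-induced fragmentation of the endoperoxide at the unhindered C5–H give the 4-substituted 5-hydroxybutenolide regioselectively, whose ring-open aldehyde is reduced by NaBH4 and relactonises on acidification without touching the carbinol centre or the monosubstituted olefin.

**Step 3**
Reactants: 5 (5E,9E)-6,10,14-trimethylpentadeca-5,9,13-trien-2-one (farnesylacetone)
Product: 6 (5E,9E)-6,10,14-trimethylpentadeca-1,5,9,13-tetraen-2-yl trifluoromethanesulfonate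
Conditions: KHMDS, THF, −78 °C; PhNTf2, −78 → 0 °C
Reagents that add atoms: N-phenylbis(trifluoromethanesulfonimide), O=S(=O)(N(c1ccccc1)S(=O)(=O)C(F)(F)F)C(F)(F)F
Why: Kinetic enolisation of the methyl ketone on the methyl side by a bulky amide base followed by O-sulfonylation gives the terminal alkenyl triflate and leaves the trisubstituted olefins untouched.

**Step 4**
Reactants: 6 (5E,9E)-6,10,14-trimethylpentadeca-1,5,9,13-tetraen-2-yl trifluoromethanesulfonate, 4 4-[(1R)-1-hydroxybut-3-en-1-yl]furan-2(5H)-one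
Product: 7 (1R)-1-(5-oxo-2,5-dihydrofuran-3-yl)but-3-en-1-yl (5E,9E)-6,10,14-trimethyl-2-methylidenepentadeca-5,9,13-trienoate
Conditions: Pd(OAc)2 (5 mol %), dppf (6 mol %), CO (1 atm), Et3N, DMAP (20 mol %), DMF, 50 °C
Reagents that add atoms: carbon monoxide, [C-]#[O+]
Why: Pd(0)-catalysed alkoxycarbonylation of an alkenyl triflate (oxidative addition, CO insertion, alcoholysis of the acyl-palladium with DMAP as acyl shuttle) gives the 2-substituted acrylate ester directly with no change at the carbinol centre.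

**Step 5**
Reactants: 7 (1R)-1-(5-oxo-2,5-dihydrofuran-3-yl)but-3-en-1-yl (5E,9E)-6,10,14-trimethyl-2-methylidenepentadeca-5,9,13-trienoate
Product: 9 (1R)-1-(5-oxo-2,5-dihydrofuran-3-yl)but-3-en-1-yl 2-methylidene-4-[(4aS,8aS)-2,5,5,8a-tetramethyl-3,4,4a,5,6,7,8,8a-octahydronaphthalen-1-yl]butanoate, via bicyclic C8 carbocation 8 (not isolated)
Conditions: confined IDPi Brønsted acid (List type, the antipode that leads to the (4aS,8aS) decalin 9; 5 mol %), (CF3)3COH, 0 °C; then TfOH (5 mol %), CH2Cl2, −20 °C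
Reagents that add atoms: none
Why: Proposed new method: the confined chiral acid protonates one face of the terminal isopropylidene group, the all-E triene closes through a chair–chair anti-addition cascade (Stork–Eschenmoser) that sets C4a and C8a as the trans-fused (4aS,8aS) decalin under catalyst control, the conjugated acrylate olefin is too electron-poor to add to the C8 cation so the cascade stops there, and loss of the axial neighbouring H under acid-equilibrating conditions gives the most substituted, tetrasubstituted ring olefin; the closest known reactions are the IDPi-catalysed cyclisation of homofarnesol to (−)-ambrox, BINOL·SnCl4-induced polyprenoid cyclisations and the acid isomerisation of labd-7-enes and labd-8(17)-enes to labd-8-enes.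

**Step 6**
Reactants: 9 (1R)-1-(5-oxo-2,5-dihydrofuran-3-yl)but-3-en-1-yl 2-methylidene-4-[(4aS,8aS)-2,5,5,8a-tetramethyl-3,4,4a,5,6,7,8,8a-octahydronaphthalen-1-yl]butanoate
Product: 10 (6R)-6-(5-oxo-2,5-dihydrofuran-3-yl)-3-{2-[(4aS,8aS)-2,5,5,8a-tetramethyl-3,4,4a,5,6,7,8,8a-octahydronaphthalen-1-yl]ethyl}-5,6-dihydro-2H-pyran-2-one
Conditions: Grubbs II (5 mol %), CH2Cl2, 40 °C
Reagents that add atoms: none
Why: Ring-closing metathesis between the terminal vinyl group and the 1,1-disubstituted acrylate closes the α,β-unsaturated δ-lactone and thereby fixes the Z geometry of the future trisubstituted olefin, while the tetrasubstituted ring olefin and the butenolide are inert to the catalyst.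

**Step 7**
Reactants: 10 (6R)-6-(5-oxo-2,5-dihydrofuran-3-yl)-3-{2-[(4aS,8aS)-2,5,5,8a-tetramethyl-3,4,4a,5,6,7,8,8a-octahydronaphthalen-1-yl]ethyl}-5,6-dihydro-2H-pyran-2-one
Product: 12 4-[(1R,3Z)-1-hydroxy-4-(hydroxymethyl)-6-[(4aS,8aS)-2,5,5,8a-tetramethyl-3,4,4a,5,6,7,8,8a-octahydronaphthalen-1-yl]hex-3-en-1-yl]furan-2(5H)-one, via lithium furanolate 11 (not isolated)
Conditions: LiHMDS (1.05 equiv), THF, −78 °C; DIBAL-H (4 equiv), −78 → 0 °C; aq. Rochelle salt
Reagents that add atoms: none
Why: Proposed new method: in-situ enolate protection, in which one equivalent of LiHMDS removes only the butenolide γ-H (the anion is an aromatic furan-2-olate and is inert to hydride) so that DIBAL-H reduces only the δ-lactone by 1,2-addition to the (Z)-allylic 1,5-diol with the ring-derived geometry and the carbinol centre retained, and aqueous work-up reprotonates the furanolate to the butenolide; the closest known reaction type is protection of a ketone as its enolate during hydride reduction of an ester.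

**Compound list**
1 | furan-3-carbaldehyde | O=Cc1ccoc1 | starting material
2 | (1R)-1-(furan-3-yl)but-3-en-1-ol | C=CC[C@@H](O)c1ccoc1 | intermediate
3 | 5-hydroxy-4-[(1R)-1-hydroxybut-3-en-1-yl]furan-2(5H)-one (C5 epimers; not isolated) | C=CC[C@@H](O)C1=CC(=O)OC1O | intermediate
4 | 4-[(1R)-1-hydroxybut-3-en-1-yl]furan-2(5H)-one | C=CC[C@@H](O)C1=CC(=O)OC1 | intermediate
5 | (5E,9E)-6,10,14-trimethylpentadeca-5,9,13-trien-2-one (farnesylacetone) | CC(=O)CC/C=C(\C)CC/C=C(\C)CCC=C(C)C | starting material
6 | (5E,9E)-6,10,14-trimethylpentadeca-1,5,9,13-tetraen-2-yl trifluoromethanesulfonate | C=C(OS(=O)(=O)C(F)(F)F)CC/C=C(\C)CC/C=C(\C)CCC=C(C)C | intermediate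
7 | (1R)-1-(5-oxo-2,5-dihydrofuran-3-yl)but-3-en-1-yl (5E,9E)-6,10,14-trimethyl-2-methylidenepentadeca-5,9,13-trienoate | C=CC[C@@H](OC(=O)C(=C)CC/C=C(\C)CC/C=C(\C)CCC=C(C)C)C1=CC(=O)OC1 | intermediate
8 | labdane-type C8 tertiary carbocation formed from 7 after closure of rings A and B (trans-decalin, H on the side-chain carbon trans to the angular methyl; not isolated) | C[C+]1[C@H](CCC(=C)C(=O)O[C@H](CC=C)C2=CC(=O)OC2)[C@@]3(C)CCCC(C)(C)[C@@H]3CC1 | intermediate
9 | (1R)-1-(5-oxo-2,5-dihydrofuran-3-yl)but-3-en-1-yl 2-methylidene-4-[(4aS,8aS)-2,5,5,8a-tetramethyl-3,4,4a,5,6,7,8,8a-octahydronaphthalen-1-yl]butanoate | CC1=C(CCC(=C)C(=O)O[C@H](CC=C)C2=CC(=O)OC2)[C@@]3(C)CCCC(C)(C)[C@@H]3CC1 | intermediate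
10 | (6R)-6-(5-oxo-2,5-dihydrofuran-3-yl)-3-{2-[(4aS,8aS)-2,5,5,8a-tetramethyl-3,4,4a,5,6,7,8,8a-octahydronaphthalen-1-yl]ethyl}-5,6-dihydro-2H-pyran-2-one | CC1=C(CCC2=CC[C@@H](OC2=O)C3=CC(=O)OC3)[C@@]4(C)CCCC(C)(C)[C@@H]4CC1 | intermediate
11 | lithium 4-[(2R)-6-oxo-5-{2-[(4aS,8aS)-2,5,5,8a-tetramethyl-3,4,4a,5,6,7,8,8a-octahydronaphthalen-1-yl]ethyl}-3,6-dihydro-2H-pyran-2-yl]furan-2-olate (not isolated) | [Li+].CC1=C(CCC2=CC[C@@H](OC2=O)c3coc([O-])c3)[C@@]4(C)CCCC(C)(C)[C@@H]4CC1 | intermediate
12 | 4-[(1R,3Z)-1-hydroxy-4-(hydroxymethyl)-6-[(4aS,8aS)-2,5,5,8a-tetramethyl-3,4,4a,5,6,7,8,8a-octahydronaphthalen-1-yl]hex-3-en-1-yl]furan-2(5H)-one (CNP0224983.2) | CC1=C(CC/C(=C/C[C@@H](O)C2=CC(=O)OC2)CO)[C@@]2(C)CCCC(C)(C)[C@@H]2CC1 | target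

**Step count**
Total steps: 7. Longest linear sequence: 6 (steps 1, 2, 4, 5, 6, 7 from furan-3-carbaldehyde).

**Steps most likely to fail**

Step 5 (key bicyclisation). The risks are modest facial selectivity on a substrate with no terminating nucleophile, Δ7 and Δ8(17) olefin regioisomers, partial cyclisation, and backbone rearrangement during equilibration. The decalin is set by the catalyst, not by the remote carbinol, so the wrong decalin antipode appears as a diastereomer; it is removed at 10. The fallback lets a heteroatom end the cascade on a simpler substrate; it sets out from 5 and comes back at 9. The IDPi acid of the appropriate hand (or a BINOL·SnCl4 Lewis-acid-assisted Brønsted acid) cyclises farnesylacetone with the ketone oxygen as terminator to sclareol oxide F1. TsOH in refluxing benzene reopens the tertiary enol ether by E1 through its oxocarbenium ion to the thermodynamic Δ8 methyl ketone 14,15-dinorlabd-8-en-13-one F2. KHMDS/PhNTf2 gives the bicyclic alkenyl triflate F3, and Pd/CO coupling with 4 under the step 4 conditions gives 9.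

Step 7 (δ-lactone reduction beside the butenolide). The risks are incomplete or unselective furanolate formation, and butenolide reduction. The fallback gives up the selectivity and rebuilds the butenolide; it sets out from 10 and comes back at 12. DIBAL-H at −78 °C takes both lactones to lactols, and mild acid in the work-up aromatises the five-membered one, giving furyl lactol F4. NaBH4 in MeOH opens the six-membered lactol to furyl diol F5. Photooxygenation as in step 2 (O2, hν, rose bengal, i-Pr2NEt, −78 °C, where the furan reacts faster than the hindered tetrasubstituted olefin) gives hydroxybutenolide F6, and NaBH4 then gives 12.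

Step 4 (carbonylative esterification with one equivalent of a hindered, electron-poor secondary alcohol). The risks are slow alcoholysis of the acyl-palladium and Heck-type side reactions. The fallback separates carbonylation from ester formation; it sets out from 6 and comes back at 7. Pd-catalysed hydroxycarbonylation (CO, KOAc, aqueous DMF) gives 2-methylidene trienoic acid F7, and Yamaguchi esterification (2,4,6-trichlorobenzoyl chloride, Et3N, DMAP) with 4 gives 7.

**Further compounds**
F1 | step 5 | sclareol oxide (8α,13-epoxy-14,15-dinorlabd-12-ene) | CC1=CC[C@@H]2[C@@]3(C)CCCC(C)(C)[C@@H]3CC[C@@]2(C)O1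
F2 | step 5 | 4-[(4aS,8aS)-2,5,5,8a-tetramethyl-3,4,4a,5,6,7,8,8a-octahydronaphthalen-1-yl]butan-2-one (14,15-dinorlabd-8-en-13-one) | CC1=C(CCC(C)=O)[C@@]2(C)CCCC(C)(C)[C@@H]2CC1
F3 | step 5 | 4-[(4aS,8aS)-2,5,5,8a-tetramethyl-3,4,4a,5,6,7,8,8a-octahydronaphthalen-1-yl]but-1-en-2-yl trifluoromethanesulfonate | CC1=C(CCC(=C)OS(=O)(=O)C(F)(F)F)[C@@]2(C)CCCC(C)(C)[C@@H]2CC1
F4 | step 7 | (6R)-6-(furan-3-yl)-3-{2-[(4aS,8aS)-2,5,5,8a-tetramethyl-3,4,4a,5,6,7,8,8a-octahydronaphthalen-1-yl]ethyl}-5,6-dihydro-2H-pyran-2-ol (anomers) | CC1=C(CCC2=CC[C@@H](OC2O)c3ccoc3)[C@@]4(C)CCCC(C)(C)[C@@H]4CC1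
F5 | step 7 | (2Z,5R)-5-(furan-3-yl)-2-{2-[(4aS,8aS)-2,5,5,8a-tetramethyl-3,4,4a,5,6,7,8,8a-octahydronaphthalen-1-yl]ethyl}pent-2-ene-1,5-diol | CC1=C(CC/C(=C/C[C@@H](O)c2ccoc2)CO)[C@@]3(C)CCCC(C)(C)[C@@H]3CC1
F6 | step 7 | 5-hydroxy-4-[(1R,3Z)-1-hydroxy-4-(hydroxymethyl)-6-[(4aS,8aS)-2,5,5,8a-tetramethyl-3,4,4a,5,6,7,8,8a-octahydronaphthalen-1-yl]hex-3-en-1-yl]furan-2(5H)-one (C5 epimers) | CC1=C(CC/C(=C/C[C@@H](O)C2=CC(=O)OC2O)CO)[C@@]3(C)CCCC(C)(C)[C@@H]3CC1
F7 | step 4 | (5E,9E)-6,10,14-trimethyl-2-methylidenepentadeca-5,9,13-trienoic acid | C=C(CC/C=C(\C)CC/C=C(\C)CCC=C(C)C)C(=O)O
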